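**Retrosynthetic overview**

1. Numbering (order of the ring atoms in the target SMILES): C1 = CH–O-methacrylate, C2 = CH2, C3 = CH–O-isobutyrate, C4 = C(CH3), C5 = CH next to C=O, C6 = C=O, C7 = enone CH, C8 = enone C(CH3), C9 = allylic CH, C10 = CH, C11 = C(CH3)2.
2. Target ⇐ alcohol 19 (methacrylation) ⇐ cage hydroxy diketone 18 (Evans–Tishchenko: sets C1 and leaves the isobutyrate on C3–O).
3. 18 ⇐ cis-fused bicyclo[5.3.0]decenone 15 (key step): a formyl-derived diazo carbon C5 on C10 is inserted into the C6–C4 bond, so the cyclopentenone C4–C6–C7–C8–C9 becomes the cyclohexenone C4–C5–C6–C7–C8–C9 and the cyclobutane C4–C5–C10–C9 forms at once. The enabling feature is that C5 lies between the carbonyl carbon C6 and the quaternary C4 and is also bonded to C10, which sits 1,3-syn to C6 on the seven-membered ring.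
4. 15 ⇐ seven-membered ring C4–C3–C2–C1–C11–C10–C9 by aldol closure (C2–C3) of a methyl ketone onto the α-formyl quaternary centre C4 (formylation, then methylation anti to the C9 substituent; Wacker oxidation for the methyl ketone).
5. C9–C10 ⇐ Ireland–Claisen rearrangement of the 3,3-dimethylpent-4-enoate of (R)-2-methylcyclopent-2-enol (CBS reduction, the only reagent-controlled stereocentre). Ring order: cyclopentene (bought) → seven-membered ring → cyclobutane and cyclohexenone together.

Key step: step 12

**Route**

Step 1
Reactants: 1 2-methylcyclopent-2-en-1-one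
Product: 2 (R)-2-methylcyclopent-2-en-1-ol
Conditions: (S)-2-methyl-CBS-oxazaborolidine (10 mol %), BH3·SMe2, THF, −20 °C
Reagents that add atoms: none
Why: Corey–Bakshi–Shibata reduction, in which the α-substituted alkenyl arm acts as the large group, should deliver hydride to one carbonyl face and give the (R)-carbinol C7 from which all later stereocentres are relayed.

Step 2
Reactants: 2 (R)-2-methylcyclopent-2-en-1-ol; 3 3,3-dimethylpent-4-enoic acid
Product: 4 (1R)-2-methylcyclopent-2-en-1-yl 3,3-dimethylpent-4-enoate
Conditions: DCC, DMAP (cat.), CH2Cl2, 0 °C → rt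
Reagents that add atoms: none
Why: Steglich esterification acylates the secondary allylic alcohol under neutral conditions without touching the carbinol stereocentre or shifting the alkene.

Step 3
Reactants: 4 (1R)-2-methylcyclopent-2-en-1-yl 3,3-dimethylpent-4-enoate
Product: 7 (2R)-3,3-dimethyl-2-[(1R)-2-methylcyclopent-2-en-1-yl]pent-4-en-1-ol, via silyl ketene acetal 5 (not isolated), via trimethylsilyl ester 6 (not isolated)
Conditions: LDA, THF–DMPU, −78 °C; Me3SiCl; −78 → 45 °C; then LiAlH4, 0 °C
Reagents that add atoms: none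
Why: Ireland–Claisen rearrangement with in-flask hydride reduction of the silyl ester: enolisation in THF–DMPU should give ketene acetal 5 with the tert-alkyl group cis to OSiMe3, the suprafacial [3,3] shift transfers the C7–O configuration to C9, and the chair-like transition state expected here (the 2-methyl group of the cyclopentenyl unit cancels the usual boat preference of cycloalkenyl esters) places the tert-alkyl group pseudo-equatorial and so sets C10.

Step 4
Reactants: 7 (2R)-3,3-dimethyl-2-[(1R)-2-methylcyclopent-2-en-1-yl]pent-4-en-1-ol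
Product: 8 (2R)-3,3-dimethyl-2-[(1R)-2-methylcyclopent-2-en-1-yl]pent-4-enal
Conditions: Dess–Martin periodinane, CH2Cl2, 0 °C → rt
Reagents that add atoms: none
Why: Dess–Martin oxidation stops at the aldehyde and, being non-basic, should not epimerise the α-stereocentre C10.

Step 5
Reactants: 8 (2R)-3,3-dimethyl-2-[(1R)-2-methylcyclopent-2-en-1-yl]pent-4-enal
Product: 9 (5R)-5-[(2R)-1,1-dimethoxy-3,3-dimethylpent-4-en-2-yl]-1-methylcyclopent-1-ene
Conditions: HC(OMe)3, PPTS (cat.), MeOH, rt
Reagents that add atoms: trimethyl orthoformate, COC(OC)OC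
Why: Acid-catalysed acetalisation masks the aldehyde carbon (the later diazo carbon C5) for the oxidising and basic steps that follow.

Step 6
Reactants: 9 (5R)-5-[(2R)-1,1-dimethoxy-3,3-dimethylpent-4-en-2-yl]-1-methylcyclopent-1-ene
Product: 10 (4R)-4-[(2R)-1,1-dimethoxy-3,3-dimethylpent-4-en-2-yl]-3-methylcyclopent-2-en-1-one
Conditions: CrO3, 3,5-dimethylpyrazole, CH2Cl2, −20 °C
Reagents that add atoms: chromium trioxide, O=[Cr](=O)=O
Why: Allylic oxidation with the CrO3–3,5-dimethylpyrazole complex should convert the ring CH2 next to the trisubstituted alkene into the conjugated enone, since the other allylic sites are a hindered methine and a methyl group and the vinyl group has no allylic hydrogen.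

Step 7
Reactants: 10 (4R)-4-[(2R)-1,1-dimethoxy-3,3-dimethylpent-4-en-2-yl]-3-methylcyclopent-2-en-1-one
Product: 11 (4R,5Z)-4-[(2R)-1,1-dimethoxy-3,3-dimethylpent-4-en-2-yl]-5-(hydroxymethylidene)-3-methylcyclopent-2-en-1-one
Conditions: NaH, HCO2Et, THF, 0 °C → rt; AcOH quench
Reagents that add atoms: ethyl formate, CCOC=O
Why: Crossed Claisen condensation (α′-formylation) occurs at C4, the only sp3 α-carbon of the enone, and the product is held as its stabilised enolate.

Step 8
Reactants: 11 (4R,5Z)-4-[(2R)-1,1-dimethoxy-3,3-dimethylpent-4-en-2-yl]-5-(hydroxymethylidene)-3-methylcyclopent-2-en-1-one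
Product: 12 (1S,5R)-5-[(2R)-1,1-dimethoxy-3,3-dimethylpent-4-en-2-yl]-1,4-dimethyl-2-oxocyclopent-3-ene-1-carbaldehyde
Conditions: MeI, K2CO3, acetone, rt
Reagents that add atoms: iodomethane, CI
Why: C-Alkylation of the β-keto aldehyde enolate creates the quaternary centre C4, with methyl iodide approaching the planar enolate anti to the bulky C9 substituent so that the formyl group ends cis to it.

Step 9
Reactants: 12 (1S,5R)-5-[(2R)-1,1-dimethoxy-3,3-dimethylpent-4-en-2-yl]-1,4-dimethyl-2-oxocyclopent-3-ene-1-carbaldehyde
Product: 13 (1S,5R)-5-[(2R)-1,1-dimethoxy-3,3-dimethyl-4-oxopentan-2-yl]-1,4-dimethyl-2-oxocyclopent-3-ene-1-carbaldehyde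
Conditions: PdCl2 (10 mol %), Cu(OAc)2 (20 mol %), O2 (1 atm), DMA–H2O, rt
Reagents that add atoms: water, O
Why: Tsuji–Wacker oxidation converts only the terminal vinyl group (Markovnikov) into the methyl ketone, the trisubstituted ring alkene being inert and the copper acetate variant keeping the medium mild enough for the acetal.

Step 10
Reactants: 13 (1S,5R)-5-[(2R)-1,1-dimethoxy-3,3-dimethyl-4-oxopentan-2-yl]-1,4-dimethyl-2-oxocyclopent-3-ene-1-carbaldehyde
Product: 14 cis-fused 8-hydroxy-4-(dimethoxymethyl)-3,5,5,8a-tetramethyl-3a,4,5,7,8,8a-hexahydroazulene-1,6-dione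
Conditions: LiHMDS (1.05 equiv), THF, −78 °C; AcOH quench at −78 °C
Reagents that add atoms: none
Why: Intramolecular aldol addition closes the seven-membered ring: the methyl ketone has only its CH3 to enolise, the aldehyde cannot enolise, and a lithium chelate between the aldehyde and C6 carbonyl oxygens fixes the rotamer so that the tethered enolate should attack the face that puts the C3 hydroxyl syn to C6.

Step 11
Reactants: 14 cis-fused 8-hydroxy-4-(dimethoxymethyl)-3,5,5,8a-tetramethyl-3a,4,5,7,8,8a-hexahydroazulene-1,6-dione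
Product: 15 N-[2-(trifluoromethyl)benzenesulfonyl]hydrazone of the 4-carbaldehyde corresponding to 14
Conditions: 2-(CF3)C6H4SO2NHNH2, PPTS (cat.), THF–H2O, 40 °C
Reagents that add atoms: 2-(trifluoromethyl)benzenesulfonohydrazide, NNS(=O)(=O)c1ccccc1C(F)(F)F
Why: Acid-catalysed exchange of the dimethyl acetal with the sulfonyl hydrazide gives the hydrazone at the aldehyde carbon only, both ketones being flanked by quaternary carbons.

Step 12
Reactants: 15 N-[2-(trifluoromethyl)benzenesulfonyl]hydrazone of the 4-carbaldehyde corresponding to 14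
Product: 18 cage hydroxy diketone (3-hydroxy-1-oxo core of the target), via diazoalkane 16 (not isolated), via diazonium alkoxide 17 (not isolated)
Conditions: NaH (1.0 equiv), CH2Cl2 (0.005 M), −40 → 25 °C
Reagents that add atoms: none
Why: Proposed new method: Loss of arenesulfinate from the hydrazone anion gives the non-stabilised diazoalkane 16; its carbon C5 adds to the C6 carbonyl, which the syn C3 hydroxyl activates by a hydrogen bond, to give the bicyclo[2.2.1] diazonium alkoxide 17, and the C6–C4 bond then migrates to C5 with loss of N2, so that C5 is inserted between C6 and C4. The closest known reaction type is the intramolecular diazoalkane–ketone ring enlargement of (ω-diazoalkyl)cycloalkanones to bridged ketones (Tiffeneau–Demjanov-type 1,2-shift), not yet shown for a carbenoid tethered across the ring that must move a ring-fusion carbon and create a cyclobutane. The C5–C6 bond closes by 5-exo-trig addition (ring C5–C10–C9–C4–C6); the 1,2-shift then contracts that five-membered ring to the cyclobutane C4–C5–C10–C9 and enlarges the cyclopentenone C4–C6–C7–C8–C9 to the cyclohexenone C4–C5–C6–C7–C8–C9, with retention at C4 and inversion at C5. C5, the only new stereocentre, is fixed by the cis ring fusion and the syn C10 side chain of 15, because the one-carbon bridge can only be built on the face that already carries C6 and the side chain; C4, C9 and C10 pass through unchanged. The step needs migration of the quaternary C4 instead of the vinylic C7: in 17 the exo side of C5 is blocked by the C11 gem-dimethyl group and by the C3 arm of the seven-membered ring, so N2+ should sit endo, antiperiplanar to C6–C4 and gauche to C6–C7, and epoxide closure is excluded because the bridgehead C–O bond cannot reach the backside of C5. Carbene-type decay of 16 is held back by generating it below room temperature at high dilution, and the loss of N2 pays for the strain of the bicyclo[3.1.1] product.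

Step 13
Reactants: 18 cage hydroxy diketone (3-hydroxy-1-oxo core of the target)
Product: 19 C3-isobutyrate C1-alcohol of the target skeleton
Conditions: i-PrCHO (6 equiv), SmI2 (30 mol %), THF, −10 °C
Reagents that add atoms: isobutyraldehyde, CC(C)C=O
Why: Evans–Tishchenko reduction: the samarium-bound hemiacetal formed from the C3 hydroxyl and isobutyraldehyde delivers hydride within the ring to the C1 ketone (after the ring expansion the only ketone β to that hydroxyl), which should give the 1,3-anti (trans) C1 alcohol and leave the isobutyrate on C3–O.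

Step 14
Reactants: 19 C3-isobutyrate C1-alcohol of the target skeleton
Product: 20 CNP0214356.1 (target)
Conditions: methacrylic anhydride, Et3N, DMAP (cat.), BHT, CH2Cl2, 0 °C → rt
Reagents that add atoms: methacrylic anhydride, C=C(C)C(=O)OC(=O)C(C)=C
Why: DMAP-catalysed acylation of the remaining secondary alcohol installs the methacrylate last, so the acrylate never meets the diazoalkane or the enolate chemistry.

**Compound list**

1 | 2-methylcyclopent-2-en-1-one | CC1=CCCC1=O | starting material
2 | (R)-2-methylcyclopent-2-en-1-ol | O[C@H]1C(C)=CCC1 | intermediate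
3 | 3,3-dimethylpent-4-enoic acid | OC(=O)CC(C)(C)C=C | starting material
4 | (1R)-2-methylcyclopent-2-en-1-yl 3,3-dimethylpent-4-enoate | C=CC(C)(C)CC(=O)O[C@H]1C(C)=CCC1 | intermediate
5 | trimethylsilyl ketene acetal of 4, tert-alkyl group cis to OSiMe3 | C[Si](C)(C)O/C(=C\C(C)(C)C=C)O[C@H]1C(C)=CCC1 | intermediate (not isolated)
6 | trimethylsilyl (2R)-3,3-dimethyl-2-[(1R)-2-methylcyclopent-2-en-1-yl]pent-4-enoate | C[Si](C)(C)OC(=O)[C@H]([C@@H]1C(C)=CCC1)C(C)(C)C=C | intermediate (not isolated)
7 | (2R)-3,3-dimethyl-2-[(1R)-2-methylcyclopent-2-en-1-yl]pent-4-en-1-ol | OC[C@H]([C@@H]1C(C)=CCC1)C(C)(C)C=C | intermediate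
8 | (2R)-3,3-dimethyl-2-[(1R)-2-methylcyclopent-2-en-1-yl]pent-4-enal | O=C[C@H]([C@@H]1C(C)=CCC1)C(C)(C)C=C | intermediate
9 | (5R)-5-[(2R)-1,1-dimethoxy-3,3-dimethylpent-4-en-2-yl]-1-methylcyclopent-1-ene | COC(OC)[C@H]([C@@H]1C(C)=CCC1)C(C)(C)C=C | intermediate
10 | (4R)-4-[(2R)-1,1-dimethoxy-3,3-dimethylpent-4-en-2-yl]-3-methylcyclopent-2-en-1-one | COC(OC)[C@H]([C@@H]1C(C)=CC(=O)C1)C(C)(C)C=C | intermediate
11 | (4R,5Z)-4-[(2R)-1,1-dimethoxy-3,3-dimethylpent-4-en-2-yl]-5-(hydroxymethylidene)-3-methylcyclopent-2-en-1-one | COC(OC)[C@H]([C@@H]1C(C)=CC(=O)/C1=C\O)C(C)(C)C=C | intermediate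
12 | (1S,5R)-5-[(2R)-1,1-dimethoxy-3,3-dimethylpent-4-en-2-yl]-1,4-dimethyl-2-oxocyclopent-3-ene-1-carbaldehyde (formyl cis to the side chain) | COC(OC)[C@H]([C@@H]1C(C)=CC(=O)[C@]1(C)C=O)C(C)(C)C=C | intermediate
13 | (1S,5R)-5-[(2R)-1,1-dimethoxy-3,3-dimethyl-4-oxopentan-2-yl]-1,4-dimethyl-2-oxocyclopent-3-ene-1-carbaldehyde | COC(OC)[C@H]([C@@H]1C(C)=CC(=O)[C@]1(C)C=O)C(C)(C)C(C)=O | intermediate
14 | 8-hydroxy-4-(dimethoxymethyl)-3,5,5,8a-tetramethyl-3a,4,5,7,8,8a-hexahydroazulene-1,6-dione; ring fusion cis (8a-CH3 and 3a-H on one face), 8-OH and 4-CH(OMe)2 on the other face, the side of the five-membered ring | O[C@@H]1CC(=O)C(C)(C)[C@H](C(OC)OC)[C@@H]2C(C)=CC(=O)[C@]12C | intermediate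
15 | (E)-N-[2-(trifluoromethyl)benzenesulfonyl]hydrazone of the 4-carbaldehyde corresponding to 14 | O[C@@H]1CC(=O)C(C)(C)[C@H](/C=N/NS(=O)(=O)c3ccccc3C(F)(F)F)[C@@H]2C(C)=CC(=O)[C@]12C | intermediate
16 | 4-(diazomethyl) analogue of 14 | O[C@@H]1CC(=O)C(C)(C)[C@H](C=[N+]=[N-])[C@@H]2C(C)=CC(=O)[C@]12C | intermediate (not isolated)
17 | diazonium alkoxide: bicyclo[2.2.1]heptene adduct with C5–C6 bond formed, N2+ endo on C5, O− on bridgehead C6 | [O-][C@@]12C=C(C)[C@H]3[C@@H]([C@H]1[N+]#N)C(C)(C)C(=O)C[C@@H](O)[C@@]23C | intermediate (not isolated)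
18 | cage hydroxy diketone: target skeleton with C3–OH and C1=O (bicyclo[3.1.1]hept-3-en-2-one whose two one-carbon bridges are spanned, anti to the enone, by CH(OH)–CH2–C(=O)–C(CH3)2) | O=C1C[C@@H](O)[C@@]2(C)[C@@H]3C(=O)C=C(C)[C@H]2[C@@H]3C1(C)C | intermediate
19 | C3-isobutyrate, C1-alcohol of the target skeleton (C1–OH trans to C3–O) | O[C@@H]1C[C@@H](OC(=O)C(C)C)[C@@]2(C)[C@@H]3C(=O)C=C(C)[C@H]2[C@@H]3C1(C)C | intermediate
20 | CNP0214356.1 | C=C(C)C(=O)O[C@@H]1C[C@@H](OC(=O)C(C)C)[C@@]2(C)[C@@H]3C(=O)C=C(C)[C@H]2[C@@H]3C1(C)C | target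

**Step count and risks**

Total step count: 14. Longest linear sequence: 14 steps (1 → 20; acid 3 enters at step 2).

Steps most likely to fail:

Step 12 (proposed new method). The diazoalkane may be lost to carbene-type decay (1,2-hydride shift, azine formation) before it adds to the hindered conjugated carbonyl. Alternatively the wrong bond may migrate if the diazonium group forms on the exo side. The fallback uses known chemistry, sets out from 14 and returns at 18: a Tiffeneau–Demjanov route through an intramolecular nitro-aldol reaction. Acetal 14 with NH2OH·HCl and NaOAc in aqueous ethanol should give the aldoxime F1. Oxidation with sodium perborate in acetic acid should give the primary nitroalkane F2. A catalytic amine base (Et3N, THF) should close the C5–C6 bond by a reversible Henry reaction to the nitro alcohol F3, where equilibration places the nitro group on the less hindered endo side. Zn in acetic acid should reduce it to the amino alcohol F4. NaNO2 in aqueous acetic acid at 0 °C should then trigger the deaminative 1,2-shift of C4 and deliver 18.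

Step 3. Control of ketene acetal geometry may be incomplete, or the rearrangement may run through a boat-like instead of a chair-like transition state; either gives poor relative selectivity at C10 (C9 is safe, being set by suprafacial transfer). The fallback sets out from 4 and returns at 7: a lactone-templated epimerisation. The rearrangement is worked up to the free acid; if the C10-epimeric acid F5 dominates, iodolactonisation (I2, NaHCO3, MeCN) should give the cis-fused iodolactone F6. Deprotonation (LDA, THF, −78 °C) and kinetic protonation of the lactone enolate from the convex face (2,6-di-tert-butylphenol) should invert C10 and give the endo-substituted iodolactone F7. Zn in acetic acid should regenerate the ring alkene and give the acid F8, and LiAlH4 reduction then gives 7.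

Step 10. The lithium aldolate may undergo retro-aldol formyl transfer, the enone may be deprotonated at its γ-position, or the enolate may add to the non-chelated aldehyde rotamer and give the wrong face at C3. The fallback sets out from 13 and returns at 14: a samarium Reformatsky-type cyclisation. Bromination of the methyl ketone (PhNMe3Br3, THF, 0 °C) should give the bromomethyl ketone F9. SmI2 (2 equiv, THF, −78 °C) should reduce the C–Br bond selectively to the samarium(III) enolate, which adds to the aldehyde inside a samarium chelate and gives 14.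

Further compounds
F1 | step 12 | aldoxime of the 4-carbaldehyde corresponding to 14 | O[C@@H]1CC(=O)C(C)(C)[C@H](C=NO)[C@@H]2C(C)=CC(=O)[C@]12C
F2 | step 12 | 4-(nitromethyl) analogue of 14 | O[C@@H]1CC(=O)C(C)(C)[C@H](C[N+](=O)[O-])[C@@H]2C(C)=CC(=O)[C@]12C
F3 | step 12 | nitro alcohol, bicyclo[2.2.1] nitro-aldol adduct with NO2 endo on C5 and OH on C6 | O[C@@]12C=C(C)[C@H]3[C@@H]([C@H]1[N+](=O)[O-])C(C)(C)C(=O)C[C@@H](O)[C@@]23C
F4 | step 12 | amino alcohol, NH2 endo on C5 and OH on C6 | O[C@@]12C=C(C)[C@H]3[C@@H]([C@H]1N)C(C)(C)C(=O)C[C@@H](O)[C@@]23C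
F5 | step 3 | (2S)-3,3-dimethyl-2-[(1R)-2-methylcyclopent-2-en-1-yl]pent-4-enoic acid (C10 epimer) | OC(=O)[C@@H]([C@@H]1C(C)=CCC1)C(C)(C)C=C
F6 | step 3 | cis-fused iodolactone of F5 (tert-alkyl group on the convex face) | O=C1O[C@]2(C)[C@@H](I)CC[C@@H]2[C@H]1C(C)(C)C=C
F7 | step 3 | C10-inverted iodolactone (tert-alkyl group on the concave face) | O=C1O[C@]2(C)[C@@H](I)CC[C@@H]2[C@@H]1C(C)(C)C=C
F8 | step 3 | (2R)-3,3-dimethyl-2-[(1R)-2-methylcyclopent-2-en-1-yl]pent-4-enoic acid | OC(=O)[C@H]([C@@H]1C(C)=CCC1)C(C)(C)C=C
F9 | step 10 | bromomethyl ketone derived from 13 | COC(OC)[C@H]([C@@H]1C(C)=CC(=O)[C@]1(C)C=O)C(C)(C)C(=O)CBr
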